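**Plan**
- Retrosynthesis: the O7–S and O4'–S bonds are cut first (back to hispidulin), then the three benzyl ethers, then O1–C2 of the pyranone (back to a hydroxy ynone), and last O1–C8a together with C4a–C4.
- Enabling feature: on ring A the ring oxygen O1 sits on C8a and the C4 acyl carbon on the neighbouring C4a, with the C5 oxygen flanking C4a. A 3-benzyloxyaryne can take up this vicinal O,C pair from a carboxylic acid in one orientation only.
- Forward: ring A is taken from methyl 3,5-dihydroxy-4-methoxybenzoate to a 2-silylaryl triflate (6 steps), and ring B with C2–C4 comes as an arylpropiolic acid (1 step). Aryne insertion joins the two without closing a ring, ring C then closes through O1–C2, and debenzylation and disulfation finish the route.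
- Stereochemistry: the target has no stereocentre and no stereogenic double bond. Only regiocontrol is needed (aryne orientation, 6-endo closure, O7/O4' over O5 in the sulfation).

Key step: step 8

Assumption: the target is taken as the free bis(hydrogen sulfate) exactly as drawn; because aryl hydrogen sulfates hydrolyse slowly as free acids, the acid form is released cold and only at the very end.

Step 1
Reactants: 1 methyl 3,5-dihydroxy-4-methoxybenzoate
Product: 2 methyl 3,5-bis(benzyloxy)-4-methoxybenzoate
Conditions: BnBr (2.3 equiv), K2CO3, DMF, 60 °C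
Reagents that add atoms: benzyl bromide, BrCc1ccccc1
Why: Williamson etherification of the two equivalent phenols, with the methyl ester inert to carbonate in DMF.

Step 2
Reactants: 2 methyl 3,5-bis(benzyloxy)-4-methoxybenzoate
Product: 3 [3,5-bis(benzyloxy)-4-methoxyphenyl]methanol
Conditions: LiAlH4, THF, 0 °C → rt; H2O/aq NaOH work-up
Reagents that add atoms: none
Why: Hydride reduction of the ester to the benzylic alcohol, which leaves the aryl benzyl and methyl ethers untouched.

Step 3
Reactants: 3 [3,5-bis(benzyloxy)-4-methoxyphenyl]methanol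
Product: 4 3,5-bis(benzyloxy)-4-methoxybenzaldehyde
Conditions: activated MnO2 (excess), CH2Cl2, rt
Reagents that add atoms: none
Why: Benzylic alcohol oxidation with activated MnO2 stops cleanly at the aldehyde.

Step 4
Reactants: 4 3,5-bis(benzyloxy)-4-methoxybenzaldehyde
Product: 6 3,5-bis(benzyloxy)-4-methoxyphenol, via aryl formate 5 (not isolated)
Conditions: mCPBA, CH2Cl2, 0 °C → rt; aq Na2S2O3/NaHCO3 wash; K2CO3 (cat.), MeOH, rt
Reagents that add atoms: meta-chloroperoxybenzoic acid, OOC(=O)c1cccc(Cl)c1
Why: Baeyer–Villiger oxidation in which the electron-rich para-methoxyaryl group migrates in preference to hydrogen gives the aryl formate, which base-catalysed methanolysis converts into the phenol.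

Step 5
Reactants: 6 3,5-bis(benzyloxy)-4-methoxyphenol
Product: 7 3,5-bis(benzyloxy)-2-bromo-4-methoxyphenol
Conditions: NBS (1.0 equiv), CH2Cl2, −78 → 0 °C
Reagents that add atoms: N-bromosuccinimide, BrN1C(=O)CCC1=O
Why: Electrophilic aromatic bromination of a phenol whose para position is blocked and whose two ortho positions are equivalent, so one equivalent of NBS at low temperature should give a single monobromide.

Step 6
Reactants: 7 3,5-bis(benzyloxy)-2-bromo-4-methoxyphenol
Product: 10 3,5-bis(benzyloxy)-4-methoxy-2-(trimethylsilyl)phenyl trifluoromethanesulfonate, via aryl trimethylsilyl ether 8 (not isolated), via lithium 2-silylphenoxide 9 (not isolated)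
Conditions: HMDS, THF, 70 °C, then evaporate; n-BuLi (1.1 equiv), THF, −100 → −78 °C; Tf2O (1.2 equiv), −100 → −78 °C; aq NaHCO3
Reagents that add atoms: hexamethyldisilazane, C[Si](C)(C)N[Si](C)(C)C; trifluoromethanesulfonic anhydride, FC(F)(F)S(=O)(=O)OS(=O)(=O)C(F)(F)F
Why: O-silylation, bromine–lithium exchange and retro-Brook 1,3-O→C silyl migration put silicon on the carbon that carried bromine, and the phenoxide set free is triflated in the same flask, which is the standard one-pot entry to 2-silylaryl triflates.

Step 7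
Reactants: 11 1-(benzyloxy)-4-iodobenzene; 12 propiolic acid
Product: 13 3-[4-(benzyloxy)phenyl]propiolic acid
Conditions: Pd(PPh3)4 (2.5 mol %), DBU (2.4 equiv), DMSO, 35 °C; then 1 M HCl
Reagents that add atoms: none
Why: Copper-free Sonogashira coupling of the aryl iodide at the terminal C–H of the propiolate, run without copper and near room temperature so that the carboxyl group is kept.

Step 8
Reactants: 10 3,5-bis(benzyloxy)-4-methoxy-2-(trimethylsilyl)phenyl trifluoromethanesulfonate; 13 3-[4-(benzyloxy)phenyl]propiolic acid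
Product: 15 1-[2,4-bis(benzyloxy)-6-hydroxy-3-methoxyphenyl]-3-[4-(benzyloxy)phenyl]prop-2-yn-1-one, via aryne 14 (not isolated)
Conditions: 10 (1.3 equiv), CsF (4 equiv), THF, 125 °C (sealed tube); then sat. aq NH4Cl, 0 °C
Reagents that add atoms: none
Why: Fluoride removes the silyl group of 10 and triflate departs to give aryne 14; the caesium carboxylate of 13 adds through oxygen to the aryne carbon remote from the flanking benzyloxy group (future C8a), which leaves the aryl anion on the carbon next to that oxygen (future C4a). This anion attacks its own ester carbonyl through a four-membered alkoxide that opens to the 2-acylphenoxide, so O1–C8a and C4a–C4 are made in one event. The closest known reaction type is the fluoride-induced aryne σ-insertion into the acyl C–O bond of carboxylic acids, in effect an anionic Fries shift run in situ. No ring is retained and no stereocentre is created. The step needs the oxygen at C8a and not at C4a, which the distortion of the 3-alkoxyaryne and the inductive stabilisation of the anion beside the C5 oxygen secure, and it needs carbonyl attack rather than conjugate addition to the alkyne (the coumarin path), which the preferred Z-ester geometry secures by holding the carbonyl carbon next to the anion and the triple bond away from it. THF offers no acidic C–H that could quench the anion to the aryl ester; cold NH4Cl then frees phenol 15, and any material already cyclised to 16 would simply be carried into step 9.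

Step 9
Reactants: 15 1-[2,4-bis(benzyloxy)-6-hydroxy-3-methoxyphenyl]-3-[4-(benzyloxy)phenyl]prop-2-yn-1-one
Product: 16 5,7-bis(benzyloxy)-2-[4-(benzyloxy)phenyl]-6-methoxy-4H-chromen-4-one
Conditions: DMAP (20 mol %), DMF, rt → 40 °C
Reagents that add atoms: none
Why: Nucleophilic amine catalysis, in which conjugate addition of DMAP gives a β-ammonium enone that the phenol displaces by addition–elimination, closes O1–C2 in the formal 6-endo-dig sense and avoids the 5-exo aurone path.

Step 10
Reactants: 16 5,7-bis(benzyloxy)-2-[4-(benzyloxy)phenyl]-6-methoxy-4H-chromen-4-one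
Product: 17 hispidulin, 5,7-dihydroxy-2-(4-hydroxyphenyl)-6-methoxy-4H-chromen-4-one
Conditions: H2 (1 atm), 10% Pd/C, THF–MeOH, rt
Reagents that add atoms: none
Why: Hydrogenolysis of the three aryl benzyl ethers, under mild conditions that should leave the vinylogous-ester C2=C3 bond of the flavone and the methyl ether intact.

Step 11
Reactants: 17 hispidulin
Product: 18 hispidulin 7,4'-disulfate, 4-[5-hydroxy-6-methoxy-4-oxo-7-(sulfooxy)-4H-chromen-2-yl]phenyl hydrogen sulfate
Conditions: SO3·pyridine (5 equiv), pyridine, rt; then sulfonic acid cation-exchange resin (H+ form), H2O–MeOH, 0 °C; freeze-dry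
Reagents that add atoms: sulfur trioxide pyridine complex, [O-]S(=O)(=O)[n+]1ccccc1
Why: O-sulfation of phenols with an amine–SO3 complex should take the acidic, unhindered 7- and 4'-hydroxyls and spare the 5-hydroxyl, which is held in a hydrogen bond to the C4 carbonyl.

**Compound list**
1 | methyl 3,5-dihydroxy-4-methoxybenzoate | COC(=O)c1cc(O)c(OC)c(O)c1 | starting material
2 | methyl 3,5-bis(benzyloxy)-4-methoxybenzoate | COC(=O)c1cc(OCc2ccccc2)c(OC)c(OCc2ccccc2)c1 | intermediate
3 | [3,5-bis(benzyloxy)-4-methoxyphenyl]methanol | OCc1cc(OCc2ccccc2)c(OC)c(OCc2ccccc2)c1 | intermediate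
4 | 3,5-bis(benzyloxy)-4-methoxybenzaldehyde | O=Cc1cc(OCc2ccccc2)c(OC)c(OCc2ccccc2)c1 | intermediate
5 | 3,5-bis(benzyloxy)-4-methoxyphenyl formate | O=COc1cc(OCc2ccccc2)c(OC)c(OCc2ccccc2)c1 | intermediate
6 | 3,5-bis(benzyloxy)-4-methoxyphenol | Oc1cc(OCc2ccccc2)c(OC)c(OCc2ccccc2)c1 | intermediate
7 | 3,5-bis(benzyloxy)-2-bromo-4-methoxyphenol | Oc1cc(OCc2ccccc2)c(OC)c(OCc2ccccc2)c1Br | intermediate
8 | [3,5-bis(benzyloxy)-2-bromo-4-methoxyphenoxy]trimethylsilane | C[Si](C)(C)Oc1cc(OCc2ccccc2)c(OC)c(OCc2ccccc2)c1Br | intermediate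
9 | lithium 3,5-bis(benzyloxy)-4-methoxy-2-(trimethylsilyl)phenoxide | [Li+].[O-]c1cc(OCc2ccccc2)c(OC)c(OCc2ccccc2)c1[Si](C)(C)C | intermediate
10 | 3,5-bis(benzyloxy)-4-methoxy-2-(trimethylsilyl)phenyl trifluoromethanesulfonate | C[Si](C)(C)c1c(OS(=O)(=O)C(F)(F)F)cc(OCc2ccccc2)c(OC)c1OCc1ccccc1 | intermediate
11 | 1-(benzyloxy)-4-iodobenzene | Ic1ccc(OCc2ccccc2)cc1 | starting material
12 | propiolic acid | C#CC(=O)O | starting material
13 | 3-[4-(benzyloxy)phenyl]propiolic acid | OC(=O)C#Cc1ccc(OCc2ccccc2)cc1 | intermediate
14 | 3,5-bis(benzyloxy)-4-methoxy-1,2-didehydrobenzene (aryne) | C1#CC(OCc2ccccc2)=C(OC)C(OCc2ccccc2)=C1 | intermediate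
15 | 1-[2,4-bis(benzyloxy)-6-hydroxy-3-methoxyphenyl]-3-[4-(benzyloxy)phenyl]prop-2-yn-1-one | O=C(C#Cc1ccc(OCc2ccccc2)cc1)c1c(O)cc(OCc2ccccc2)c(OC)c1OCc1ccccc1 | intermediate
16 | 5,7-bis(benzyloxy)-2-[4-(benzyloxy)phenyl]-6-methoxy-4H-chromen-4-one | COc1c(OCc2ccccc2)cc2oc(-c3ccc(OCc4ccccc4)cc3)cc(=O)c2c1OCc1ccccc1 | intermediate
17 | hispidulin, 5,7-dihydroxy-2-(4-hydroxyphenyl)-6-methoxy-4H-chromen-4-one | COc1c(O)cc2oc(-c3ccc(O)cc3)cc(=O)c2c1O | intermediate
18 | hispidulin 7,4'-disulfate | COc1c(OS(=O)(=O)O)cc2oc(-c3ccc(OS(=O)(=O)O)cc3)cc(=O)c2c1O | target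

**Step count and risks**

Total step count: 11. Longest linear sequence: 10 steps (steps 1–6, then 8–11); the second branch is step 7.

Steps most likely to fail:

Step 8. The caesium arylpropiolate may lose CO2 at 125 °C before it meets the aryne. The aryl anion may be protonated to the aryl ester instead of shifting the acyl group. The phenoxide may also close unselectively in the hot mixture. The fallback avoids the aryne altogether; it sets out from 7 and 13 and returns at 15. Bromophenol 7 would be protected with MOMCl and i-Pr2NEt as 1,3-bis(benzyloxy)-4-bromo-2-methoxy-5-(methoxymethoxy)benzene F1. Bromine–lithium exchange (n-BuLi, THF, −78 °C) would give [2,4-bis(benzyloxy)-3-methoxy-6-(methoxymethoxy)phenyl]lithium F2. Acid 13 would be converted through its mixed anhydride (i-BuOCOCl, N-methylmorpholine, then MeNHOMe·HCl) into 3-[4-(benzyloxy)phenyl]-N-methoxy-N-methylprop-2-ynamide F3. Acylation of F2 by F3 would give 1-[2,4-bis(benzyloxy)-3-methoxy-6-(methoxymethoxy)phenyl]-3-[4-(benzyloxy)phenyl]prop-2-yn-1-one F4, and HCl in MeOH–THF at 0 °C would remove the acetal to rejoin the route at 15.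

Step 11. Sulfation may stop short or go too far, giving mixtures of anionic species that are hard to separate, and the sulfate monoesters may hydrolyse once they are in the free-acid form. The fallback uses protected, neutral sulfate diesters; it sets out from 17 and returns at 18. Hispidulin 17 would be treated with 2,2,2-trichloroethyl chlorosulfate, Et3N and DMAP in THF at 0 °C to give the chromatographable 4-[5-hydroxy-6-methoxy-4-oxo-7-{[(2,2,2-trichloroethoxy)sulfonyl]oxy}-4H-chromen-2-yl]phenyl 2,2,2-trichloroethyl sulfate F5. Zinc dust and ammonium formate in MeOH would then unmask both sulfates, and cation exchange to the acid form at 0 °C returns to 18.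

Step 6. The O→C silyl migration may be incomplete at a carbon flanked by two oxygen substituents, n-BuLi may metalate a benzylic position, or the aryllithium may be protonated so that bromine is lost without silylation. The fallback replaces the bromide and the silyl shift by carbamate-directed C–H lithiation; it sets out from 6 and returns at 10. Phenol 6 would be carbamoylated (ClCONEt2, NaH, THF) to 3,5-bis(benzyloxy)-4-methoxyphenyl diethylcarbamate F6. Directed ortho-lithiation (s-BuLi, TMEDA, THF, −78 °C) at the position that is also flanked by a benzyloxy group would give [2,4-bis(benzyloxy)-6-[(diethylcarbamoyl)oxy]-3-methoxyphenyl]lithium F7, which TMSCl would quench to 3,5-bis(benzyloxy)-4-methoxy-2-(trimethylsilyl)phenyl diethylcarbamate F8. Reductive removal of the carbamate (LiAlH4, THF, reflux) would give 3,5-bis(benzyloxy)-4-methoxy-2-(trimethylsilyl)phenol F9, and Tf2O with pyridine in CH2Cl2 at 0 °C would return to 10.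

**Further compounds**
F1 | step 8 | 1,3-bis(benzyloxy)-4-bromo-2-methoxy-5-(methoxymethoxy)benzene | COCOc1cc(OCc2ccccc2)c(OC)c(OCc2ccccc2)c1Br
F2 | step 8 | [2,4-bis(benzyloxy)-3-methoxy-6-(methoxymethoxy)phenyl]lithium | [Li]c1c(OCOC)cc(OCc2ccccc2)c(OC)c1OCc1ccccc1
F3 | step 8 | 3-[4-(benzyloxy)phenyl]-N-methoxy-N-methylprop-2-ynamide | CON(C)C(=O)C#Cc1ccc(OCc2ccccc2)cc1
F4 | step 8 | 1-[2,4-bis(benzyloxy)-3-methoxy-6-(methoxymethoxy)phenyl]-3-[4-(benzyloxy)phenyl]prop-2-yn-1-one | O=C(C#Cc1ccc(OCc2ccccc2)cc1)c1c(OCOC)cc(OCc2ccccc2)c(OC)c1OCc1ccccc1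
F5 | step 11 | 4-[5-hydroxy-6-methoxy-4-oxo-7-{[(2,2,2-trichloroethoxy)sulfonyl]oxy}-4H-chromen-2-yl]phenyl 2,2,2-trichloroethyl sulfate | COc1c(OS(=O)(=O)OCC(Cl)(Cl)Cl)cc2oc(-c3ccc(OS(=O)(=O)OCC(Cl)(Cl)Cl)cc3)cc(=O)c2c1O
F6 | step 6 | 3,5-bis(benzyloxy)-4-methoxyphenyl diethylcarbamate | CCN(CC)C(=O)Oc1cc(OCc2ccccc2)c(OC)c(OCc2ccccc2)c1
F7 | step 6 | [2,4-bis(benzyloxy)-6-[(diethylcarbamoyl)oxy]-3-methoxyphenyl]lithium | [Li]c1c(OC(=O)N(CC)CC)cc(OCc2ccccc2)c(OC)c1OCc1ccccc1
F8 | step 6 | 3,5-bis(benzyloxy)-4-methoxy-2-(trimethylsilyl)phenyl diethylcarbamate | CCN(CC)C(=O)Oc1cc(OCc2ccccc2)c(OC)c(OCc2ccccc2)c1[Si](C)(C)C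
F9 | step 6 | 3,5-bis(benzyloxy)-4-methoxy-2-(trimethylsilyl)phenol | Oc1cc(OCc2ccccc2)c(OC)c(OCc2ccccc2)c1[Si](C)(C)C
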